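**Plan**
1. Retrosynthesis: the sulfate O–S bond and the protecting groups are cut first, and the C3 hydroxymethyl group is traced back to an ethyl ester. The C2–C3 bond of the dihydrofuran ring is cut next, which opens the ring to an achiral benzyl aryl ether that carries an aryl diazoacetate. The aryl–C(N2) bond and the benzylic C–O ether bond are cut last, giving iodinated dihydroconiferyl alcohol, O-benzylvanillyl bromide and ethyl diazoacetate.
2. Forward: ring A (dihydroconiferyl alcohol) is iodinated ortho to its phenol, the phenol is alkylated with the guaiacyl benzyl bromide, and the diazoacetate is attached by palladium coupling. The dihydrofuran ring (O1, C2, C3, C3a, C7a) is then closed by a rhodium carbenoid C–H insertion that makes C2–C3.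
3. Enabling feature: in the open precursor the future C2–H is a methylene hydrogen flanked by the ether oxygen O1 and the electron-rich guaiacyl ring, and it lies 1,5 to the carbene carbon (future C3) held ortho on ring A. It is therefore hydridic and within reach of a five-membered insertion transition state. The ester that later becomes CH2OH is the acceptor group that tempers the carbenoid.
4. Stereochemistry: C2 (S) comes from the chiral dirhodium carboxylate, which selects one of the two enantiotopic benzylic hydrogens. The insertion gives the 2,3-cis ester, and C3 is then brought to the trans configuration of the target by thermodynamic epimerisation next to the ester, with C2 unchanged.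
5. End game: the two primary alcohols are told apart by a TBS ether (propyl chain) and a benzyl carbonate (C3 CH2OH). The chain alcohol is sulfated, and one hydrogenolysis removes the carbonate and the phenol benzyl ether.

Key step: step 6

Remark 1: the absolute sense of the insertion is assigned by analogy. S-configured N-phthaloyl amino acid dirhodium catalysts are taken to give the 2R series with benzyl aryl ethers of this type, so the R-configured catalyst is specified for 2S. Should the sense prove opposite, Rh2(S-PTAD)4 is used and nothing else changes.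
Remark 2: sulfate monoesters are carried as sodium salts. The free hydrogen sulfate drawn for the target is strongly acidic and is released only in the last work-up, cold and dilute.

**Step 1**
Reactants: 1 4-(3-hydroxypropyl)-2-methoxyphenol (dihydroconiferyl alcohol)
Product: 2 4-(3-hydroxypropyl)-2-iodo-6-methoxyphenol
Conditions: NIS (1.05 equiv), DMF, 0 °C to rt, dark
Reagents that add atoms: N-iodosuccinimide, O=C1CCC(=O)N1I
Why: Electrophilic aromatic iodination: the free phenol is the strongest donor on ring A and, with its para position and one ortho position occupied, directs iodine to the one free ortho carbon, while the primary alcohol does not react with NIS.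

**Step 2**
Reactants: 3 [4-(benzyloxy)-3-methoxyphenyl]methanol
Product: 4 1-(benzyloxy)-4-(bromomethyl)-2-methoxybenzene
Conditions: PBr3 (0.4 equiv), Et2O, 0 °C; used crude
Reagents that add atoms: phosphorus tribromide, BrP(Br)Br
Why: Conversion of a benzylic alcohol into the bromide by PBr3 (substitution through the phosphite ester) is reliable for electron-rich benzyl alcohols and leaves the phenol benzyl ether intact.

**Step 3**
Reactants: 2 4-(3-hydroxypropyl)-2-iodo-6-methoxyphenol; 4 1-(benzyloxy)-4-(bromomethyl)-2-methoxybenzene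
Product: 5 3-(4-{[4-(benzyloxy)-3-methoxyphenyl]methoxy}-3-iodo-5-methoxyphenyl)propan-1-ol
Conditions: K2CO3 (1.5 equiv), DMF, rt
Reagents that add atoms: none
Why: Williamson ether synthesis: carbonate deprotonates only the phenol and not the aliphatic alcohol, and the phenoxide is O-alkylated by the reactive benzylic bromide.

**Step 4**
Reactants: 5 3-(4-{[4-(benzyloxy)-3-methoxyphenyl]methoxy}-3-iodo-5-methoxyphenyl)propan-1-ol
Product: 6 tert-butyl[3-(4-{[4-(benzyloxy)-3-methoxyphenyl]methoxy}-3-iodo-5-methoxyphenyl)propoxy]dimethylsilane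
Conditions: TBSCl (1.2 equiv), imidazole (2.5 equiv), CH2Cl2, rt
Reagents that add atoms: tert-butyldimethylsilyl chloride, CC(C)(C)[Si](C)(C)Cl
Why: Standard silylation of a primary alcohol (imidazole-activated silyl chloride), which masks the chain alcohol against O–H insertion in step 6 and marks it for later selective release.

**Step 5**
Reactants: 6 tert-butyl[3-(4-{[4-(benzyloxy)-3-methoxyphenyl]methoxy}-3-iodo-5-methoxyphenyl)propoxy]dimethylsilane; 7 ethyl diazoacetate (1.3 equiv)
Product: 8 ethyl 2-(2-{[4-(benzyloxy)-3-methoxyphenyl]methoxy}-5-{3-[(tert-butyldimethylsilyl)oxy]propyl}-3-methoxyphenyl)-2-diazoacetate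
Conditions: Pd(PPh3)4 (5 mol %), PPh3 (10 mol %), Ag2CO3 (0.5 equiv), Et3N (1.3 equiv), toluene, rt
Reagents that add atoms: none
Why: Palladium-catalysed cross-coupling of an aryl iodide with an acceptor-substituted diazomethane with retention of the diazo group: oxidative addition of zerovalent palladium into the C–I bond, transfer of the diazoacetate carbon (deprotonated with the help of silver carbonate and the amine) to palladium and reductive elimination all run at room temperature, below the threshold for loss of N2.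

**Step 6**
Reactants: 8 ethyl 2-(2-{[4-(benzyloxy)-3-methoxyphenyl]methoxy}-5-{3-[(tert-butyldimethylsilyl)oxy]propyl}-3-methoxyphenyl)-2-diazoacetate
Product: 10 ethyl (2S,3R)-2-[4-(benzyloxy)-3-methoxyphenyl]-5-{3-[(tert-butyldimethylsilyl)oxy]propyl}-7-methoxy-2,3-dihydro-1-benzofuran-3-carboxylate (2,3-cis), via dirhodium carbenoid 9 (not isolated)
Conditions: Rh2(R-PTAD)4 [dirhodium tetrakis((R)-N-phthaloyl-(1-adamantyl)glycinate)] (1 mol %), 4 Å MS, toluene, −60 °C, slow addition of 8, then −40 °C
Reagents that add atoms: none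
Why: Rh2(R-PTAD)4 (both rhodium atoms divalent) takes N2 from 8 to give the electrophilic donor/acceptor carbenoid 9, whose carbene carbon (future C3) inserts into one methylene C–H bond of the ArCH2–O unit through a concerted, asynchronous three-centre transition state with hydride-transfer character, so that C2–C3 forms while the hydrogen moves to C3. The closest known reaction type is the enantioselective intramolecular 1,5 C–H insertion of ortho-benzyloxy aryldiazoacetates with N-phthaloyl amino acid dirhodium carboxylates, which gives cis-2-aryl-2,3-dihydrobenzofuran-3-carboxylates. The dihydrofuran ring closes in the 1,5-insertion mode (carbene carbon to the fifth atom along C3–C3a–C7a–O1–C2, a five-membered closure), the only ring size that the ortho arrangement on ring A allows. C2 is set by the chiral carboxylate pocket, which selects one of the two enantiotopic benzylic hydrogens and replaces it with retention, and C3 is set cis to the C2 aryl group by the compact transition state in which the same ligand wall fixes the carbenoid face; C3 is inverted in step 7, so only the C2 control has to persist. The step needs site selectivity for this methylene over the PhCH2–O, SiO–CH2, OCH3 and ester ethyl C–H bonds and chemoselectivity over carbene dimerisation, arene cyclopropanation and O–H insertion; the 1,5 relation, the hydridic character of a C–H flanked by O1 and the electron-rich guaiacyl ring, slow addition at low temperature and exclusion of water secure them.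

**Step 7**
Reactants: 10 ethyl (2S,3R)-2-[4-(benzyloxy)-3-methoxyphenyl]-5-{3-[(tert-butyldimethylsilyl)oxy]propyl}-7-methoxy-2,3-dihydro-1-benzofuran-3-carboxylate
Product: 11 ethyl (2S,3S)-2-[4-(benzyloxy)-3-methoxyphenyl]-5-{3-[(tert-butyldimethylsilyl)oxy]propyl}-7-methoxy-2,3-dihydro-1-benzofuran-3-carboxylate (2,3-trans)
Conditions: NaOEt (0.2 equiv), EtOH/THF, 0 °C to rt
Reagents that add atoms: none
Why: Base-mediated epimerisation under thermodynamic control: reversible deprotonation at C3 (acidified by the ester and ring A) and reprotonation move the kinetic cis ester to the more stable trans isomer, in which the C2 aryl group and the C3 ester lie on opposite faces of the dihydrofuran ring, while C2 carries no acidic hydrogen and keeps its configuration; a catalytic amount of the matching alkoxide at low temperature is used to hold back E1cB opening of the ring.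

**Step 8**
Reactants: 11 ethyl (2S,3S)-2-[4-(benzyloxy)-3-methoxyphenyl]-5-{3-[(tert-butyldimethylsilyl)oxy]propyl}-7-methoxy-2,3-dihydro-1-benzofuran-3-carboxylate
Product: 12 {(2S,3R)-2-[4-(benzyloxy)-3-methoxyphenyl]-5-{3-[(tert-butyldimethylsilyl)oxy]propyl}-7-methoxy-2,3-dihydro-1-benzofuran-3-yl}methanol
Conditions: LiBH4 (1.5 equiv), THF, 0 °C to rt; aqueous work-up
Reagents that add atoms: none
Why: Hydride reduction of an ester to the primary alcohol with LiBH4, which is mild enough to leave the silyl and benzyl ethers and the ring untouched and should reduce the ester faster than it epimerises C3.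

**Step 9**
Reactants: 12 {(2S,3R)-2-[4-(benzyloxy)-3-methoxyphenyl]-5-{3-[(tert-butyldimethylsilyl)oxy]propyl}-7-methoxy-2,3-dihydro-1-benzofuran-3-yl}methanol
Product: 13 benzyl {(2S,3R)-2-[4-(benzyloxy)-3-methoxyphenyl]-5-{3-[(tert-butyldimethylsilyl)oxy]propyl}-7-methoxy-2,3-dihydro-1-benzofuran-3-yl}methyl carbonate
Conditions: CbzCl (1.5 equiv), pyridine (3 equiv), DMAP (10 mol %), CH2Cl2, 0 °C to rt
Reagents that add atoms: benzyl chloroformate, O=C(Cl)OCc1ccccc1
Why: DMAP-catalysed O-acylation of the primary alcohol with a chloroformate installs a carbonate that withstands fluoride and sulfation and leaves under the same hydrogenolysis as the phenol benzyl ether.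

**Step 10**
Reactants: 13 benzyl {(2S,3R)-2-[4-(benzyloxy)-3-methoxyphenyl]-5-{3-[(tert-butyldimethylsilyl)oxy]propyl}-7-methoxy-2,3-dihydro-1-benzofuran-3-yl}methyl carbonate
Product: 14 benzyl {(2S,3R)-2-[4-(benzyloxy)-3-methoxyphenyl]-5-(3-hydroxypropyl)-7-methoxy-2,3-dihydro-1-benzofuran-3-yl}methyl carbonate
Conditions: HF·pyridine, pyridine/THF, 0 °C to rt
Reagents that add atoms: none
Why: Fluoride-driven cleavage of a primary silyl ether (strong Si–F bond) under buffered conditions that spare the benzyl carbonate, the benzyl ether and the acid-sensitive cyclic benzylic ether.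

**Step 11**
Reactants: 14 benzyl {(2S,3R)-2-[4-(benzyloxy)-3-methoxyphenyl]-5-(3-hydroxypropyl)-7-methoxy-2,3-dihydro-1-benzofuran-3-yl}methyl carbonate
Product: 15 sodium 3-[(2S,3R)-2-[4-(benzyloxy)-3-methoxyphenyl]-3-({[(benzyloxy)carbonyl]oxy}methyl)-7-methoxy-2,3-dihydro-1-benzofuran-5-yl]propyl sulfate
Conditions: SO3·pyridine (3 equiv), pyridine, rt; then aq. NaHCO3, C18 reversed-phase chromatography
Reagents that add atoms: sulfur trioxide pyridine complex, O=S(=O)([O-])[n+]1ccccc1; sodium hydrogen carbonate, [Na+].OC(=O)[O-]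
Why: O-Sulfation of the only free hydroxyl group with the sulfur trioxide pyridine complex, followed by cation exchange to the sodium salt, which also removes the pyridine that would slow the hydrogenolysis in step 12.

**Step 12**
Reactants: 15 sodium 3-[(2S,3R)-2-[4-(benzyloxy)-3-methoxyphenyl]-3-({[(benzyloxy)carbonyl]oxy}methyl)-7-methoxy-2,3-dihydro-1-benzofuran-5-yl]propyl sulfate
Product: 18 3-[(2S,3R)-2-(4-hydroxy-3-methoxyphenyl)-3-(hydroxymethyl)-7-methoxy-2,3-dihydro-1-benzofuran-5-yl]propyl hydrogen sulfate (target), via carbonic acid monoester 16 (not isolated), via sodium salt of the target 17 (not isolated)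
Conditions: H2 (1 atm), 10% Pd/C, MeOH, rt, short reaction time; filtration; then aq. HCl (1.0 equiv), 0 °C, C18 desalting, lyophilisation
Reagents that add atoms: none
Why: Catalytic hydrogenolysis should cleave the phenol benzyl ether and the benzyl carbonate (the carbonic acid monoester 16 loses CO2 spontaneously) much faster than the cyclic C2–O1 benzylic ether and does not touch the sulfate monoester; one equivalent of acid then converts the sodium salt 17 into the hydrogen sulfate drawn for the target.

**Compound list**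
1 | 4-(3-hydroxypropyl)-2-methoxyphenol (dihydroconiferyl alcohol) | COc1cc(CCCO)ccc1O | starting material
2 | 4-(3-hydroxypropyl)-2-iodo-6-methoxyphenol | COc1cc(CCCO)cc(I)c1O | intermediate
3 | [4-(benzyloxy)-3-methoxyphenyl]methanol | COc1cc(CO)ccc1OCc1ccccc1 | starting material
4 | 1-(benzyloxy)-4-(bromomethyl)-2-methoxybenzene | COc1cc(CBr)ccc1OCc1ccccc1 | intermediate
5 | 3-(4-{[4-(benzyloxy)-3-methoxyphenyl]methoxy}-3-iodo-5-methoxyphenyl)propan-1-ol | COc1cc(COc2c(I)cc(CCCO)cc2OC)ccc1OCc1ccccc1 | intermediate
6 | tert-butyl[3-(4-{[4-(benzyloxy)-3-methoxyphenyl]methoxy}-3-iodo-5-methoxyphenyl)propoxy]dimethylsilane | COc1cc(COc2c(I)cc(CCCO[Si](C)(C)C(C)(C)C)cc2OC)ccc1OCc1ccccc1 | intermediate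
7 | ethyl diazoacetate | CCOC(=O)C=[N+]=[N-] | starting material
8 | ethyl 2-(2-{[4-(benzyloxy)-3-methoxyphenyl]methoxy}-5-{3-[(tert-butyldimethylsilyl)oxy]propyl}-3-methoxyphenyl)-2-diazoacetate | CCOC(=O)C(=[N+]=[N-])c1cc(CCCO[Si](C)(C)C(C)(C)C)cc(OC)c1OCc1ccc(OCc2ccccc2)c(OC)c1 | intermediate
9 | dirhodium carbenoid of 8 (not isolated; the Rh2 unit is abbreviated to one Rh atom and the four carboxylate ligands are not drawn) | CCOC(=O)C(=[Rh])c1cc(CCCO[Si](C)(C)C(C)(C)C)cc(OC)c1OCc1ccc(OCc2ccccc2)c(OC)c1 | intermediate
10 | ethyl (2S,3R)-2-[4-(benzyloxy)-3-methoxyphenyl]-5-{3-[(tert-butyldimethylsilyl)oxy]propyl}-7-methoxy-2,3-dihydro-1-benzofuran-3-carboxylate (cis) | COc1cc([C@H]2Oc3c(OC)cc(CCCO[Si](C)(C)C(C)(C)C)cc3[C@H]2C(=O)OCC)ccc1OCc1ccccc1 | intermediate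
11 | ethyl (2S,3S)-2-[4-(benzyloxy)-3-methoxyphenyl]-5-{3-[(tert-butyldimethylsilyl)oxy]propyl}-7-methoxy-2,3-dihydro-1-benzofuran-3-carboxylate (trans) | COc1cc([C@H]2Oc3c(OC)cc(CCCO[Si](C)(C)C(C)(C)C)cc3[C@@H]2C(=O)OCC)ccc1OCc1ccccc1 | intermediate
12 | {(2S,3R)-2-[4-(benzyloxy)-3-methoxyphenyl]-5-{3-[(tert-butyldimethylsilyl)oxy]propyl}-7-methoxy-2,3-dihydro-1-benzofuran-3-yl}methanol | COc1cc([C@H]2Oc3c(OC)cc(CCCO[Si](C)(C)C(C)(C)C)cc3[C@@H]2CO)ccc1OCc1ccccc1 | intermediate
13 | benzyl {(2S,3R)-2-[4-(benzyloxy)-3-methoxyphenyl]-5-{3-[(tert-butyldimethylsilyl)oxy]propyl}-7-methoxy-2,3-dihydro-1-benzofuran-3-yl}methyl carbonate | COc1cc([C@H]2Oc3c(OC)cc(CCCO[Si](C)(C)C(C)(C)C)cc3[C@@H]2COC(=O)OCc2ccccc2)ccc1OCc1ccccc1 | intermediate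
14 | benzyl {(2S,3R)-2-[4-(benzyloxy)-3-methoxyphenyl]-5-(3-hydroxypropyl)-7-methoxy-2,3-dihydro-1-benzofuran-3-yl}methyl carbonate | COc1cc([C@H]2Oc3c(OC)cc(CCCO)cc3[C@@H]2COC(=O)OCc2ccccc2)ccc1OCc1ccccc1 | intermediate
15 | sodium 3-[(2S,3R)-2-[4-(benzyloxy)-3-methoxyphenyl]-3-({[(benzyloxy)carbonyl]oxy}methyl)-7-methoxy-2,3-dihydro-1-benzofuran-5-yl]propyl sulfate | COc1cc([C@H]2Oc3c(OC)cc(CCCOS(=O)(=O)[O-])cc3[C@@H]2COC(=O)OCc2ccccc2)ccc1OCc1ccccc1.[Na+] | intermediate
16 | sodium 3-[(2S,3R)-3-[(carboxyoxy)methyl]-2-(4-hydroxy-3-methoxyphenyl)-7-methoxy-2,3-dihydro-1-benzofuran-5-yl]propyl sulfate (not isolated) | COc1cc([C@H]2Oc3c(OC)cc(CCCOS(=O)(=O)[O-])cc3[C@@H]2COC(=O)O)ccc1O.[Na+] | intermediate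
17 | sodium 3-[(2S,3R)-2-(4-hydroxy-3-methoxyphenyl)-3-(hydroxymethyl)-7-methoxy-2,3-dihydro-1-benzofuran-5-yl]propyl sulfate (not isolated) | COc1cc([C@H]2Oc3c(OC)cc(CCCOS(=O)(=O)[O-])cc3[C@@H]2CO)ccc1O.[Na+] | intermediate
18 | 3-[(2S,3R)-2-(4-hydroxy-3-methoxyphenyl)-3-(hydroxymethyl)-7-methoxy-2,3-dihydro-1-benzofuran-5-yl]propyl hydrogen sulfate | COc1cc([C@H]2Oc3c(OC)cc(CCCOS(=O)(=O)O)cc3[C@@H]2CO)ccc1O | target

**Step count**
Total steps: 12. Longest linear sequence: 11 steps (steps 1 and 3 to 12 from compound 1; equally steps 2 to 12 from compound 3).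

**Steps most likely to fail**

Step 5. The hindered, electron-rich ortho-alkoxy aryl iodide may undergo oxidative addition and diazoacetate transfer too slowly, so that decomposition of the diazo ester (carbene dimerisation, palladium carbene formation) wins. The fallback sets out from 6 and comes back at 8. It installs the two-carbon unit first and the diazo group afterwards. A Negishi-type coupling of 6 with the Reformatsky reagent BrZnCH2CO2Et (from ethyl bromoacetate and zinc dust; Pd(dba)2, Q-phos, THF, 50 °C) should give ethyl 2-(2-{[4-(benzyloxy)-3-methoxyphenyl]methoxy}-5-{3-[(tert-butyldimethylsilyl)oxy]propyl}-3-methoxyphenyl)acetate F1. A Regitz diazo transfer to F1 (4-acetamidobenzenesulfonyl azide, DBU, MeCN, 0 °C to rt) then gives 8.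

Step 6. The catalyst may discriminate poorly between the two enantiotopic benzylic hydrogens, or the cis/trans control may erode, leaving material of low enantiomeric purity that cannot be upgraded later. The fallback sets out from 6 and comes back at 12. It moves the stereocontrol to a covalently bound lactamide auxiliary, which also makes the stereoisomers separable diastereomers.
- Ethyl (S)-lactate and pyrrolidine (neat, 60 °C) give (2S)-2-hydroxy-1-(pyrrolidin-1-yl)propan-1-one F2.
- Bromoacetyl bromide and pyridine in CH2Cl2 convert F2 into (2S)-1-oxo-1-(pyrrolidin-1-yl)propan-2-yl bromoacetate F3.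
- N,N'-Ditosylhydrazine and DBU in THF turn F3 into (2S)-1-oxo-1-(pyrrolidin-1-yl)propan-2-yl diazoacetate F4.
- Coupling of F4 with 6 under the conditions of step 5 gives the auxiliary-bearing aryldiazoacetate F5.
- Rh2(DOSP)4 [dirhodium tetrakis(N-(4-dodecylphenylsulfonyl)prolinate)] in CH2Cl2 should close F5 to the trans-dihydrobenzofuran lactamide ester F6, with auxiliary and catalyst enantiomer chosen as the matched pair and the diastereomers separated on silica. The antipodal auxiliary from ethyl (R)-lactate is taken if the sense of induction requires it.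
- LiBH4 in THF cleaves F6 reductively to alcohol 12 and returns the auxiliary, so steps 7 and 8 are not needed.

Step 12. Hydrogenolysis on the polar sulfate salt may be slow (traces of pyridine, poor solubility), and prolonged exposure invites reductive opening of the benzylic C2–O1 bond. Partly deprotected sulfates are also hard to separate, and the free acid may decompose during its release. The fallback sets out from 12 and comes back at 17. It moves the hydrogenolysis to a lipophilic, neutral stage and ends with a mild methanolysis.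
- H2, 10% Pd/C in EtOAc removes the phenol benzyl ether of 12 to give 4-[(2S,3R)-5-{3-[(tert-butyldimethylsilyl)oxy]propyl}-3-(hydroxymethyl)-7-methoxy-2,3-dihydro-1-benzofuran-2-yl]-2-methoxyphenol F7, which can be purified on silica.
- Ac2O, pyridine and DMAP give the diacetate F8.
- HF·pyridine frees the chain alcohol to give the diacetate alcohol F9.
- SO3·pyridine followed by aq. NaHCO3 gives the diacetate sodium sulfate F10.
- K2CO3 (catalytic) in MeOH at 0 °C removes both acetates to give 17, which is protonated as in step 12.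

**Further compounds**
F1 | step 5 | ethyl 2-(2-{[4-(benzyloxy)-3-methoxyphenyl]methoxy}-5-{3-[(tert-butyldimethylsilyl)oxy]propyl}-3-methoxyphenyl)acetate | CCOC(=O)Cc1cc(CCCO[Si](C)(C)C(C)(C)C)cc(OC)c1OCc1ccc(OCc2ccccc2)c(OC)c1
F2 | step 6 | (2S)-2-hydroxy-1-(pyrrolidin-1-yl)propan-1-one | C[C@H](O)C(=O)N1CCCC1
F3 | step 6 | (2S)-1-oxo-1-(pyrrolidin-1-yl)propan-2-yl bromoacetate | C[C@H](OC(=O)CBr)C(=O)N1CCCC1
F4 | step 6 | (2S)-1-oxo-1-(pyrrolidin-1-yl)propan-2-yl diazoacetate | C[C@H](OC(=O)C=[N+]=[N-])C(=O)N1CCCC1
F5 | step 6 | (2S)-1-oxo-1-(pyrrolidin-1-yl)propan-2-yl 2-(2-{[4-(benzyloxy)-3-methoxyphenyl]methoxy}-5-{3-[(tert-butyldimethylsilyl)oxy]propyl}-3-methoxyphenyl)-2-diazoacetate | C[C@H](OC(=O)C(=[N+]=[N-])c1cc(CCCO[Si](C)(C)C(C)(C)C)cc(OC)c1OCc1ccc(OCc2ccccc2)c(OC)c1)C(=O)N1CCCC1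
F6 | step 6 | (2S)-1-oxo-1-(pyrrolidin-1-yl)propan-2-yl (2S,3S)-2-[4-(benzyloxy)-3-methoxyphenyl]-5-{3-[(tert-butyldimethylsilyl)oxy]propyl}-7-methoxy-2,3-dihydro-1-benzofuran-3-carboxylate | COc1cc([C@H]2Oc3c(OC)cc(CCCO[Si](C)(C)C(C)(C)C)cc3[C@@H]2C(=O)O[C@@H](C)C(=O)N2CCCC2)ccc1OCc1ccccc1
F7 | step 12 | 4-[(2S,3R)-5-{3-[(tert-butyldimethylsilyl)oxy]propyl}-3-(hydroxymethyl)-7-methoxy-2,3-dihydro-1-benzofuran-2-yl]-2-methoxyphenol | COc1cc([C@H]2Oc3c(OC)cc(CCCO[Si](C)(C)C(C)(C)C)cc3[C@@H]2CO)ccc1O
F8 | step 12 | 4-[(2S,3R)-3-(acetoxymethyl)-5-{3-[(tert-butyldimethylsilyl)oxy]propyl}-7-methoxy-2,3-dihydro-1-benzofuran-2-yl]-2-methoxyphenyl acetate | COc1cc([C@H]2Oc3c(OC)cc(CCCO[Si](C)(C)C(C)(C)C)cc3[C@@H]2COC(C)=O)ccc1OC(C)=O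
F9 | step 12 | 4-[(2S,3R)-3-(acetoxymethyl)-5-(3-hydroxypropyl)-7-methoxy-2,3-dihydro-1-benzofuran-2-yl]-2-methoxyphenyl acetate | COc1cc([C@H]2Oc3c(OC)cc(CCCO)cc3[C@@H]2COC(C)=O)ccc1OC(C)=O
F10 | step 12 | sodium 3-[(2S,3R)-3-(acetoxymethyl)-2-(4-acetoxy-3-methoxyphenyl)-7-methoxy-2,3-dihydro-1-benzofuran-5-yl]propyl sulfate | COc1cc([C@H]2Oc3c(OC)cc(CCCOS(=O)(=O)[O-])cc3[C@@H]2COC(C)=O)ccc1OC(C)=O.[Na+]
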